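The catalyst comes out of every step as it went in, so its 20 mM stayed constant, and each step it drives behaved as pseudo-first-order with a fixed constant.

    target → over-reaction product (k1 = 0.038 min⁻¹)
    target + catalyst ⇌ isomer of the product A + catalyst, rate k2*[catalyst]*[target] forward; the back reaction follows from the equilibrium constant (K2 = 3.1, k2 = 0.13 M⁻¹ min⁻¹)
    isomer of the product A + catalyst ⇌ isomer of the product B + catalyst, rate k3*[catalyst]*[isomer of the product A] forward; the back reaction follows from the equilibrium constant (K3 = 0.22, k3 = 0.019 M⁻¹ min⁻¹)
    isomer of the product B ⇌ substrate (k4 = 0.0063 min⁻¹)
    substrate + catalyst ⇌ target + catalyst, rate k5*[substrate]*[catalyst] forward; the back reaction follows from the equilibrium constant (K5 = 1.5, k5 = 13 M⁻¹ min⁻¹)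

in all of them: catalyst 20 mM; time 2.5 h

| flask | substrate |
|---|---|
| midnight | 1.3 M (fed, over 0.80 h) |
| spring | 1.3 M (fed, over 2.5 h) |
| summer | 1.3 M (fed, over 8.0 h) |
| dawn | 1.3 M (fed, over 25 h) |

- amount of target at the end, in percent of the substrate charged for midnight, spring, summer, dawn, in this order
- the shape of the row from first to last (rises all the way / hardly changes / falls, then rises / rises, then falls / falls all the way)

- percentages count the whole charge, also what has not yet gone in
- "hardly changes" means that all values lie within two and a half points (for a concentration: within two and a half percent of the largest)
- run time (midnight): 2.5 h

I followed one rate: how fast the pool of substrate plus target filled. Substrate passed to target with a constant of 0.260 min⁻¹. I held the two at their equilibrium, which puts 60.0% of the pool in target. Target left with a constant of 0.0406 min⁻¹, the over-reaction plus the forward step to isomer of the product A. So I took: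

pool drain constant λ = target share × loss constant of target = 0.0244 min⁻¹

This is the pool drain constant, the share of the pool that is target times the loss constant of target. The interconversion was much faster than this drain, so the equilibrium was a fair assumption. I left out the passage from substrate to isomer of the product B, whose constant of 0.00644 min⁻¹ comes to 0.00258 min⁻¹ on the substrate share of the pool, which is smaller than the drain, and I left out every return to the pool.

At the start the pool filled at the feed rate, which in spring was 0.520 M h⁻¹. The drain slowed that rate by the factor exp(−λt), which had reached 0.0259 by the end of the run. Integrating gave:

pool during the feed = (feed rate / λ) × (1 − exp(−λt))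

pool after the feed = pool at the end of the feed × exp(−λ × time since the feed stopped)

In spring the feed ended at the sampling time, so target came to 16.0% of the charge. At midnight the feed stopped early, and the wait afterwards cut the pool by a further factor of 0.0833, which left 2.95%. In summer the feed outlasted the run, and its feed rate was lower than spring's, so target had to sink with it. I committed to rises, then falls, with spring at the top.

The forecast gave 3.2%, 14.8%, 4.6% and 1.5%, also rises, then falls, holding that “target tracks the feed rate while dosing”.

The flasks gave 3.30%, 14.9%, 4.65% and 1.49%, so the row rises, then falls, and my spring figure stood 1.1 percentage points above the flask. At the end of the midnight run, the step to over-reaction product used target 15 times as fast as the forward step to isomer of the product A. The midnight flask also shows the stretch after the feed. The same 0.0244 min⁻¹ gives a fall by a factor of 0.0833 over that wait. In the midnight flask, target went from 32.0% at 0.800 h to 3.30% at 2.50 h, a factor of 0.103.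

The numbers stand for no real mixture, and the outcome is calculated.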